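| flask | substrate | partner | second reagent | remark | time |
|---|---|---|---|---|---|
| spring | 0.12 M | 0.060 M | 0.14 M | run made earlier |  |
| noon | 0.12 M | 0.060 M | 0.94 M | run made earlier |  |
| south-west | 0.12 M | 0.0600 M | 0.100 M |  | 25 h |
| north-east | 0.12 M | 0.0600 M | 0.200 M |  | 25 h |
| north | 0.12 M | 0.0600 M | 0.400 M |  | 25 h |
| south | 0.12 M | 0.0600 M | 0.800 M |  | 25 h |

- spring (time / h: intermediate / %, target / %, substrate / %): 1.50: 6, 0, 93; 4.00: 14, 0, 90; 8.00: 15, 0, 84; 12.0: 19, 4, 78; 20.0: 21, 4, 72
- noon (time / h: intermediate / %, target / %, substrate / %): 1.33: 4, 0, 95; 2.50: 7, 0, 91; 5.00: 8, 0, 85; 10.0: 8, 11, 78; 20.0: 5, 22, 74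

(scatter of a reading: 2 percentage points)

- "hardly changes" means that all values lie within two and a half points (for a concentration: within two and a half percent of the largest)

1. amount of intermediate at the end, in percent of the substrate charged for south-west, north-east, north, south, in this order
2. how that number moves from the first to the last of them (falls, then rises / falls all the way / rises all the way / hardly changes / rises, then falls)

1. If second reagent stays near its charge, intermediate decays in a pseudo-first-order way, and the noon run gives the constant. Between 10.0 h and 20.0 h target gains 11 percentage points of the substrate charge over a mean intermediate of 6.50%, so the reading is 0.180 L mol⁻¹ h⁻¹.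

2. Constant, second reagent and time multiply to 0.450 for south-west: the lifetime count, the number of intermediate lifetimes that fit into the run. North-east, north and south have 0.900, 1.80 and 3.60.

3. The feed is the substrate lost: 28.0% in spring and 26.0% at noon, at the same time and with very different second reagent. My own reckoning takes an even feed, which leaves feed × (1 − e^−N)/N as intermediate: 22.5%, 18.5%, 13.0%, 7.56%.

4. Is one number enough? Spring, with a count of 0.504, gives 22.0% against a reading of 21%. But the noon substrate has lost 15.0% by 5.00 h, so the feed comes early, and high counts will reckon high.

5. The forecast gives 21%, 16%, 10%, 4%, shape falls all the way: “the intermediate falls steadily as reagent increases”. It lies below my row at the south end.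

6. The flasks give 21.9%, 16.9%, 10.5%, 4.72%, shape falls all the way.

    substrate + partner → intermediate (k = 0.693 L mol⁻¹ h⁻¹)
    second reagent + intermediate → target (k = 0.163 L mol⁻¹ h⁻¹)
    partner ⇌ dormant form (K = 1.74, k = 0.0722 h⁻¹)

South-west, with a count of 0.450, stands at 21.9% against the reckoned 22.5%. South, with a count of 3.60, stands at 4.72%, below its 7.56%, with partner down to 12% of its charge. The count sees second reagent, but the feed draws on partner. With the depletion of partner taken away, south holds 15.6% of intermediate instead of 4.72%.

The data come from a simulation for an exercise, and the scatter is random.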